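**Plan**

- Retrosynthesis: the C8 ester, the tert-butyl ester and a 6,15-lactol acetal are removed first, then the ring is opened at C5–C10. The vinyl group on C10 and the 2-substituted allyl group on C5 sit on adjacent carbons of the cyclohexane (C5–C10) and form a hexa-1,5-diene, C2=C1–C10–C5–C4=C3. This is the retron of the germacrane-to-elemane [3,3] event, run here on an open chain as a palladium-templated allyl–allyl reductive elimination.
- The chain is cut at C6–C7 into a γ-hydroxybutenolide (C3, C4, C5, C6, C15) and a (Z)-2-(bromomethyl)enoate made from geranyl acetate (C1, C2, C7–C14).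
- Forward: geranyl acetate → aldehyde → α-oxyamination → Morita–Baylis–Hillman adduct → allylic bromide. An indium Barbier union closes the butenolide O6–C15 (temporary ring, C15 at the acid level). Borylation and closure of C5–C10 give the six-membered ring. Then C8 ketone → alcohol, lactone → lactol acetal, acylation and unmasking.
- Stereochemistry: C8 is set by organocatalysis and relayed to C7 and C6 in the Barbier step. The butenolide (C6) and the E alkene relay to C5 and C10 in the ring closure. C8 is then erased as a ketone and reset from the ring by hydride delivery anti to the axial C10 methyl.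

Key step: step 10

Remark: atoms are numbered as in elemanes (ring C5 to C10; C14 methyl on C10; vinyl C1=C2 on C10; C3=C4 with C15 on C5; C11=C13 with C12 on C7); the lactol carbon C15 of 15, 16, 20 and 21 is an uncontrolled epimer mixture that disappears in step 15.

Step 1
Reactants: 1 geranyl acetate
Product: 3 (2E)-3-methyl-6-oxohex-2-en-1-yl acetate, via 6,7-epoxygeranyl acetate 2 (not isolated)
Conditions: mCPBA, CH2Cl2, 0 °C; then H5IO6, THF/H2O, 0 °C to rt
Reagents that add atoms: mCPBA O=C(OO)c1cccc(Cl)c1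
Why: Prilezhaev epoxidation should pick the electron-rich 6,7-alkene (the 2,3-alkene is deactivated by the allylic acetate) and periodic acid cleaves the epoxide through its diol to the aldehyde and acetone, leaving the E alkene (later C10=C1) and the acetate (later the C2 leaving group).

Step 2
Reactants: 3 (2E)-3-methyl-6-oxohex-2-en-1-yl acetate
Product: 4 (2E,5S)-3-methyl-6-oxo-5-[(2,2,6,6-tetramethylpiperidin-1-yl)oxy]hex-2-en-1-yl acetate
Conditions: TEMPO, CuCl2·2H2O (10 mol %), enantiopure 5-benzyl-2-tert-butyl-3-methylimidazolidin-4-one·CF3CO2H (20 mol %, the enantiomer that gives the 5S product), air, acetone, −20 °C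
Reagents that add atoms: TEMPO CC1(C)CCCC(C)(C)N1[O]
Why: Organocatalytic α-oxyamination: the chiral enamine of 3 is trapped by copper-activated TEMPO on its open face, which sets C8 under catalyst control and installs a bulky, non-nucleophilic oxygen substituent that is inert to the later metal steps.

Step 3
Reactants: 4 (2E,5S)-3-methyl-6-oxo-5-[(2,2,6,6-tetramethylpiperidin-1-yl)oxy]hex-2-en-1-yl acetate
Product: 5 tert-butyl (4S,6E)-8-acetoxy-3-hydroxy-6-methyl-2-methylidene-4-[(2,2,6,6-tetramethylpiperidin-1-yl)oxy]oct-6-enoate (both C3 epimers)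
Conditions: tert-butyl acrylate (excess), DABCO, 1,4-dioxane/H2O, rt
Reagents that add atoms: tert-butyl acrylate C=CC(=O)OC(C)(C)C
Why: Morita–Baylis–Hillman reaction of the inductively activated α-oxy aldehyde joins the acrylate α-carbon (C11) to C7; the new carbinol centre does not matter because it becomes sp2 in step 4.

Step 4
Reactants: 5 tert-butyl (4S,6E)-8-acetoxy-3-hydroxy-6-methyl-2-methylidene-4-[(2,2,6,6-tetramethylpiperidin-1-yl)oxy]oct-6-enoate
Product: 6 tert-butyl (2Z,4S,6E)-8-acetoxy-2-(bromomethyl)-6-methyl-4-[(2,2,6,6-tetramethylpiperidin-1-yl)oxy]octa-2,6-dienoate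
Conditions: NBS, Me2S, CH2Cl2, −20 °C to rt
Reagents that add atoms: N-bromosuccinimide O=C1CCC(=O)N1Br
Why: The bromodimethylsulfonium salt activates the allylic hydroxyl and bromide enters at the CH2 terminus with allylic transposition (SN2'), which should give the more stable Z bromide with C8 cis to CH2Br and trans to the ester.

Step 5
Reactants: 7 furan-3-ylmethanol
Product: 8 [2-(trimethylsilyl)furan-3-yl]methanol
Conditions: n-BuLi (2.2 equiv), THF, −78 to 0 °C; Me3SiCl (1.05 equiv), −78 °C to rt; aq NH4Cl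
Reagents that add atoms: chlorotrimethylsilane C[Si](C)(C)Cl
Why: Directed ortho-metalation: the lithium alkoxide steers the second deprotonation to C2 of the furan, and C-silylation (directly or by 1,4 O-to-C silyl shift) gives the 2-silylfuran.

Step 6
Reactants: 8 [2-(trimethylsilyl)furan-3-yl]methanol
Product: 9 methyl [2-(trimethylsilyl)furan-3-yl]methyl carbonate
Conditions: ClCO2Me, pyridine, CH2Cl2, 0 °C
Reagents that add atoms: methyl chloroformate COC(=O)Cl
Why: Acylation of the primary alcohol installs the carbonate that later serves as the leaving group at C3.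

Step 7
Reactants: 9 methyl [2-(trimethylsilyl)furan-3-yl]methyl carbonate
Product: 10 (5-hydroxy-2-oxo-2,5-dihydrofuran-3-yl)methyl methyl carbonate (racemic hemiacetal)
Conditions: O2, hν, tetraphenylporphyrin (cat.), CH2Cl2, −78 °C; then H2O, rt
Reagents that add atoms: oxygen O=O
Why: Singlet-oxygen [4+2] cycloaddition to the furan followed by silyl migration in the endoperoxide places the carboxyl carbon at the silylated position, so only the α-substituted γ-hydroxybutenolide should form.

Step 8
Reactants: 6 tert-butyl (2Z,4S,6E)-8-acetoxy-2-(bromomethyl)-6-methyl-4-[(2,2,6,6-tetramethylpiperidin-1-yl)oxy]octa-2,6-dienoate; 10 (5-hydroxy-2-oxo-2,5-dihydrofuran-3-yl)methyl methyl carbonate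
Product: 11 tert-butyl (3S,4S,6E)-8-acetoxy-3-[(2S)-4-{[(methoxycarbonyl)oxy]methyl}-5-oxo-2,5-dihydrofuran-2-yl]-6-methyl-2-methylidene-4-[(2,2,6,6-tetramethylpiperidin-1-yl)oxy]oct-6-enoate
Conditions: In powder, THF/H2O (1:1), rt; then 1 M HCl
Reagents that add atoms: none
Why: Barbier allylation: the (Z)-allylindium adds through its γ-carbon C7 to the aldehyde tautomer of 10 in a chair transition state (syn C6/C7 pair), on the face opposite the bulky C8 aminoxy group, which allylic 1,3-strain holds with H8 eclipsing the alkene, and the cis-hydroxy acid lactonises to the butenolide on acidification.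

Step 9
Reactants: 11 tert-butyl (3S,4S,6E)-8-acetoxy-3-[(2S)-4-{[(methoxycarbonyl)oxy]methyl}-5-oxo-2,5-dihydrofuran-2-yl]-6-methyl-2-methylidene-4-[(2,2,6,6-tetramethylpiperidin-1-yl)oxy]oct-6-enoate
Product: 12 tert-butyl (3S,4S,6E)-8-acetoxy-6-methyl-2-methylidene-3-{(2S)-5-oxo-4-[(4,4,5,5-tetramethyl-1,3,2-dioxaborolan-2-yl)methyl]-2,5-dihydrofuran-2-yl}-4-[(2,2,6,6-tetramethylpiperidin-1-yl)oxy]oct-6-enoate
Conditions: Pd2(dba)3 (cat.), B2pin2, THF, rt
Reagents that add atoms: bis(pinacolato)diboron CC1(C)OB(OC1(C)C)B1OC(C)(C)C(C)(C)O1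
Why: Miyaura-type allylic borylation: zerovalent palladium ionises the doubly activated (Morita–Baylis–Hillman-type) carbonate much faster than the allylic acetate, and the released methoxide activates the diboron for transfer to the CH2 terminus, which keeps the butenolide conjugated.

Step 10
Reactants: 12 tert-butyl (3S,4S,6E)-8-acetoxy-6-methyl-2-methylidene-3-{(2S)-5-oxo-4-[(4,4,5,5-tetramethyl-1,3,2-dioxaborolan-2-yl)methyl]-2,5-dihydrofuran-2-yl}-4-[(2,2,6,6-tetramethylpiperidin-1-yl)oxy]oct-6-enoate
Product: 13 tert-butyl (5R,6S,7S,8S,10S)-8-[(2,2,6,6-tetramethylpiperidin-1-yl)oxy]elema-1,3,11(13)-trien-15,6-olid-12-oate (cis-fused α-methylene-γ-lactone C15(=O)–O–C6)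
Conditions: Pd2(dba)3 (cat.), 1,2-bis(diphenylphosphino)benzene, CsF, THF/H2O (10:1), 60 °C, high dilution
Reagents that add atoms: none
Why: Proposed new method: zerovalent palladium ionises the allylic acetate to a prenyl-type allylpalladium, fluoride-assisted boron-to-palladium transfer of the 2-acylallyl unit gives a bis(allyl)palladium, and 3,3'-reductive elimination through a chair-like array C3–C4–C5···C10–C1–C2 with palladium bridging C2 and C3 (a metal-templated counterpart of the germacrane-to-elemane Cope rearrangement) forms C5–C10 and releases the C1=C2 vinyl and C4=C3 methylidene groups; the closest known reactions are the branched-selective palladium-catalysed coupling of allylboronates with allylic electrophiles, which builds vicinal tertiary and quaternary centres, and intramolecular couplings of allylstannanes with allyl carboxylates to 1,2-divinylcycloalkanes. The six-membered carbocycle closes by union of the two inner allyl termini, exo to both allyl units, through an eleven-membered palladacycle. C5 is controlled by the planar butenolide, which holds O6 in the plane of C4=C5 so that C10 can only reach the face of C5 on which C7 lies, giving the cis-fused lactone. C10 is controlled by the E geometry of C1=C10 in the chair array, which places C9 pseudo-equatorial and the methyl pseudo-axial, anti to H5, so that vinyl ends trans to C4. The step needs 3,3' over 1,1' coupling, secured by the small-bite-angle bisphosphine and by six- over ten-membered ring formation, and chair over boat, helped by the fact that O8 is still equatorial so the axial methyl meets only O6.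

Step 11
Reactants: 13 tert-butyl (5R,6S,7S,8S,10S)-8-[(2,2,6,6-tetramethylpiperidin-1-yl)oxy]elema-1,3,11(13)-trien-15,6-olid-12-oate
Product: 14 tert-butyl (5R,6S,7S,10S)-8-oxoelema-1,3,11(13)-trien-15,6-olid-12-oate
Conditions: mCPBA, NaHCO3, CH2Cl2, 0 °C
Reagents that add atoms: none
Why: Peracid oxidation of the alkoxyamine nitrogen and elimination of the hydroxylamine should turn the C8–O–N unit directly into the ketone, while the electron-poor methylidene groups and the hindered vinyl group are left alone.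

Step 12
Reactants: 14 tert-butyl (5R,6S,7S,10S)-8-oxoelema-1,3,11(13)-trien-15,6-olid-12-oate
Product: 16 tert-butyl (5R,6S,7R,8R,10S)-8-hydroxy-15-methoxy-6,15-epoxyelema-1,3,11(13)-trien-12-oate, via lactol 15 (not isolated)
Conditions: iBu2AlH, CH2Cl2, −78 °C; then MeOH, PPTS, rt
Reagents that add atoms: methanol CO
Why: Hydride should reach the C8 ketone from the α face, anti to the axial C10 methyl and the axial C6–O bond (both 1,3 to C8), giving the axial 8β alcohol, while the strained α-methylene lactone is reduced to the lactol faster than the hindered tert-butyl acrylate; acid-catalysed acetalisation then masks O6 and O15 together.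

Step 13
Reactants: 17 3-methylfuran-2(5H)-one
Product: 19 (2Z)-4-acetoxy-2-methylbut-2-enoic acid, via sodium (2Z)-4-hydroxy-2-methylbut-2-enoate 18 (not isolated)
Conditions: NaOH (1 equiv), H2O, 0 °C to rt, evaporate; Ac2O, pyridine, DMAP (cat.), 0 °C; aqueous work-up to pH 3
Reagents that add atoms: sodium hydroxide [Na+].[OH-]; acetic anhydride CC(=O)OC(C)=O
Why: Saponification of the butenolide fixes the Z geometry it already has, and acetylation of the salt before acidification blocks relactonisation.

Step 14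
Reactants: 16 tert-butyl (5R,6S,7R,8R,10S)-8-hydroxy-15-methoxy-6,15-epoxyelema-1,3,11(13)-trien-12-oate; 19 (2Z)-4-acetoxy-2-methylbut-2-enoic acid
Product: 20 tert-butyl (5R,6S,7R,8R,10S)-8-{[(2Z)-4-acetoxy-2-methylbut-2-enoyl]oxy}-15-methoxy-6,15-epoxyelema-1,3,11(13)-trien-12-oate
Conditions: 19, 2,4,6-trichlorobenzoyl chloride, Et3N, toluene, rt; then 16, DMAP, rt
Reagents that add atoms: none
Why: Yamaguchi esterification through the mixed anhydride acylates the only free hydroxyl (O6 and O15 are tied in the acetal) under conditions known to preserve angelate-type Z geometry.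

Step 15
Reactants: 20 tert-butyl (5R,6S,7R,8R,10S)-8-{[(2Z)-4-acetoxy-2-methylbut-2-enoyl]oxy}-15-methoxy-6,15-epoxyelema-1,3,11(13)-trien-12-oate
Product: 22 tert-butyl (5R,6S,7S,8R,10S)-8-{[(2Z)-4-acetoxy-2-methylbut-2-enoyl]oxy}-6,15-dihydroxyelema-1,3,11(13)-trien-12-oate, via lactol 21 (not isolated)
Conditions: AcOH/THF/H2O, 35 °C; then NaBH4, CeCl3·7H2O, MeOH, 0 °C
Reagents that add atoms: water O
Why: Mild acetal hydrolysis gives the lactol, whose open hydroxy-enal form is reduced 1,2 under Luche conditions to the 6,15-diol without touching the three esters.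

Step 16
Reactants: 22 tert-butyl (5R,6S,7S,8R,10S)-8-{[(2Z)-4-acetoxy-2-methylbut-2-enoyl]oxy}-6,15-dihydroxyelema-1,3,11(13)-trien-12-oate
Product: 23 (5R,6S,7S,8R,10S)-8-{[(2Z)-4-acetoxy-2-methylbut-2-enoyl]oxy}-6,15-dihydroxyelema-1,3,11(13)-trien-12-oic acid (target)
Conditions: Me3SiOTf, 2,6-lutidine, CH2Cl2, 0 °C; then citric acid, MeOH/H2O
Reagents that add atoms: none
Why: Silyl triflate-mediated cleavage of the tert-butyl ester (carbonyl silylation, loss of 2-methylpropene, hydrolysis of the silyl ester on work-up) is non-protic, spares the other two esters and, by transient silylation of O6 and O15, should keep the γ-hydroxy acid from lactonising.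

**Compound list**

1 | geranyl acetate | CC(=O)OC/C=C(\C)CCC=C(C)C | starting material
2 | 6,7-epoxygeranyl acetate (racemic) | CC(=O)OC/C=C(\C)CCC1OC1(C)C | intermediate
3 | (2E)-3-methyl-6-oxohex-2-en-1-yl acetate | CC(=O)OC/C=C(\C)CCC=O | intermediate
4 | (2E,5S)-3-methyl-6-oxo-5-[(2,2,6,6-tetramethylpiperidin-1-yl)oxy]hex-2-en-1-yl acetate | CC(=O)OC/C=C(\C)C[C@H](ON1C(C)(C)CCCC1(C)C)C=O | intermediate
5 | tert-butyl (4S,6E)-8-acetoxy-3-hydroxy-6-methyl-2-methylidene-4-[(2,2,6,6-tetramethylpiperidin-1-yl)oxy]oct-6-enoate (both C3 epimers) | CC(=O)OC/C=C(\C)C[C@H](ON1C(C)(C)CCCC1(C)C)C(O)C(=C)C(=O)OC(C)(C)C | intermediate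
6 | tert-butyl (2Z,4S,6E)-8-acetoxy-2-(bromomethyl)-6-methyl-4-[(2,2,6,6-tetramethylpiperidin-1-yl)oxy]octa-2,6-dienoate | CC(=O)OC/C=C(\C)C[C@H](ON1C(C)(C)CCCC1(C)C)/C=C(\CBr)C(=O)OC(C)(C)C | intermediate
7 | furan-3-ylmethanol | OCc1ccoc1 | starting material
8 | [2-(trimethylsilyl)furan-3-yl]methanol | OCc1ccoc1[Si](C)(C)C | intermediate
9 | methyl [2-(trimethylsilyl)furan-3-yl]methyl carbonate | COC(=O)OCc1ccoc1[Si](C)(C)C | intermediate
10 | (5-hydroxy-2-oxo-2,5-dihydrofuran-3-yl)methyl methyl carbonate (racemic hemiacetal) | COC(=O)OCC1=CC(O)OC1=O | intermediate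
11 | tert-butyl (3S,4S,6E)-8-acetoxy-3-[(2S)-4-{[(methoxycarbonyl)oxy]methyl}-5-oxo-2,5-dihydrofuran-2-yl]-6-methyl-2-methylidene-4-[(2,2,6,6-tetramethylpiperidin-1-yl)oxy]oct-6-enoate | CC(=O)OC/C=C(\C)C[C@H](ON1C(C)(C)CCCC1(C)C)[C@@H](C(=C)C(=O)OC(C)(C)C)[C@H]1OC(=O)C(COC(=O)OC)=C1 | intermediate
12 | tert-butyl (3S,4S,6E)-8-acetoxy-6-methyl-2-methylidene-3-{(2S)-5-oxo-4-[(4,4,5,5-tetramethyl-1,3,2-dioxaborolan-2-yl)methyl]-2,5-dihydrofuran-2-yl}-4-[(2,2,6,6-tetramethylpiperidin-1-yl)oxy]oct-6-enoate | CC(=O)OC/C=C(\C)C[C@H](ON1C(C)(C)CCCC1(C)C)[C@@H](C(=C)C(=O)OC(C)(C)C)[C@H]1OC(=O)C(CB2OC(C)(C)C(C)(C)O2)=C1 | intermediate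
13 | tert-butyl (5R,6S,7S,8S,10S)-8-[(2,2,6,6-tetramethylpiperidin-1-yl)oxy]elema-1,3,11(13)-trien-15,6-olid-12-oate | C=C[C@]1(C)C[C@H](ON2C(C)(C)CCCC2(C)C)[C@@H](C(=C)C(=O)OC(C)(C)C)[C@H]2OC(=O)C(=C)[C@@H]12 | intermediate
14 | tert-butyl (5R,6S,7S,10S)-8-oxoelema-1,3,11(13)-trien-15,6-olid-12-oate | C=C[C@]1(C)CC(=O)[C@@H](C(=C)C(=O)OC(C)(C)C)[C@H]2OC(=O)C(=C)[C@@H]12 | intermediate
15 | tert-butyl (5R,6S,7R,8R,10S)-8,15-dihydroxy-6,15-epoxyelema-1,3,11(13)-trien-12-oate (lactol, C15 epimers) | C=C[C@]1(C)C[C@@H](O)[C@@H](C(=C)C(=O)OC(C)(C)C)[C@H]2OC(O)C(=C)[C@@H]12 | intermediate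
16 | tert-butyl (5R,6S,7R,8R,10S)-8-hydroxy-15-methoxy-6,15-epoxyelema-1,3,11(13)-trien-12-oate (C15 epimers) | C=C[C@]1(C)C[C@@H](O)[C@@H](C(=C)C(=O)OC(C)(C)C)[C@H]2OC(OC)C(=C)[C@@H]12 | intermediate
17 | 3-methylfuran-2(5H)-one | CC1=CCOC1=O | starting material
18 | sodium (2Z)-4-hydroxy-2-methylbut-2-enoate | [Na+].[O-]C(=O)/C(C)=C\CO | intermediate
19 | (2Z)-4-acetoxy-2-methylbut-2-enoic acid | CC(=O)OC/C=C(/C)C(=O)O | intermediate
20 | tert-butyl (5R,6S,7R,8R,10S)-8-{[(2Z)-4-acetoxy-2-methylbut-2-enoyl]oxy}-15-methoxy-6,15-epoxyelema-1,3,11(13)-trien-12-oate (C15 epimers) | C=C[C@]1(C)C[C@@H](OC(=O)/C(C)=C\COC(C)=O)[C@@H](C(=C)C(=O)OC(C)(C)C)[C@H]2OC(OC)C(=C)[C@@H]12 | intermediate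
21 | tert-butyl (5R,6S,7R,8R,10S)-8-{[(2Z)-4-acetoxy-2-methylbut-2-enoyl]oxy}-15-hydroxy-6,15-epoxyelema-1,3,11(13)-trien-12-oate (lactol, C15 epimers) | C=C[C@]1(C)C[C@@H](OC(=O)/C(C)=C\COC(C)=O)[C@@H](C(=C)C(=O)OC(C)(C)C)[C@H]2OC(O)C(=C)[C@@H]12 | intermediate
22 | tert-butyl (5R,6S,7S,8R,10S)-8-{[(2Z)-4-acetoxy-2-methylbut-2-enoyl]oxy}-6,15-dihydroxyelema-1,3,11(13)-trien-12-oate | C=C[C@]1(C)C[C@@H](OC(=O)/C(C)=C\COC(C)=O)[C@@H](C(=C)C(=O)OC(C)(C)C)[C@@H](O)[C@H]1C(=C)CO | intermediate
23 | (5R,6S,7S,8R,10S)-8-{[(2Z)-4-acetoxy-2-methylbut-2-enoyl]oxy}-6,15-dihydroxyelema-1,3,11(13)-trien-12-oic acid | C=C[C@]1(C)C[C@@H](OC(=O)/C(C)=C\COC(C)=O)[C@@H](C(=C)C(=O)O)[C@@H](O)[C@H]1C(=C)CO | target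

**Count and risks**

Total step count: 16. Longest linear sequence: 12 steps (from 1 through steps 1–4, 8–12 and 14–16).

Steps most likely to fail:

(a) Step 10 (Proposed new method). The boron-to-palladium transfer of the electron-poor 2-acylallylboronate may be slow, so that protodeboronation competes; fluoride may epimerise the butenolide γ-position C6; or the coupling may run through the outer CH2 termini. The fallback sets out from 11 and returns at 13. Boron is left out and the two allylic esters of 11 are coupled reductively by zerovalent nickel (NiBr2(PPh3)2 cat., Zn dust, DMF, high dilution), the classical bis(allyl)nickel coupling known to close 1,2-divinylcyclohexanes and medium-ring 1,5-dienes. Union of the inner termini should give 13 directly. Union of the outer termini should give the ten-membered diene tert-butyl (6S,7S,8S)-8-[(2,2,6,6-tetramethylpiperidin-1-yl)oxy]germacra-1(10),4,11(13)-trien-15,6-olid-12-oate (C1=C10 E; C4=C5 trans in the carbocycle) F1. Heating the crude product in toluene at 110 °C should convert F1 into 13 by Cope rearrangement through the same butenolide-locked chair.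

(b) Step 8. Transfer of configuration from C8 to C7 may be weak, with the aldehyde entering on both faces of the allylindium, or the syn C6/C7 relationship may erode in the loose aqueous transition state. The fallback sets out from 6 and 10 and returns at 11. Bromide 6 is converted (Pd2(dba)3 cat., B2pin2, THF) into the allylboronate tert-butyl (2E,4S,6E)-8-acetoxy-6-methyl-2-[(4,4,5,5-tetramethyl-1,3,2-dioxaborolan-2-yl)methyl]-4-[(2,2,6,6-tetramethylpiperidin-1-yl)oxy]octa-2,6-dienoate F2 (same alkene geometry as 6). F2 is added to 10 under catalysis by a chiral BINOL-derived phosphoric acid (toluene, rt; then dilute HCl). The tight six-membered boron-centred chair should enforce the syn pair and the catalyst, matched with C8, should fix the face; lactonisation gives 11.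

(c) Step 14. The activated enoic acid may isomerise from Z to E under nucleophilic catalysis, and acylation of the axial C8 hydroxyl, flanked 1,3-diaxially by the C10 methyl and O6, may be slow. The fallback sets out from 16 and returns at 20, and builds the alkene on the ester instead. Compound 16 is acylated with 2-[bis(2,2,2-trifluoroethoxy)phosphoryl]propanoic acid (DCC, DMAP, CH2Cl2) to tert-butyl (5R,6S,7R,8R,10S)-8-({2-[bis(2,2,2-trifluoroethoxy)phosphoryl]propanoyl}oxy)-15-methoxy-6,15-epoxyelema-1,3,11(13)-trien-12-oate F3. Still–Gennari olefination of F3 (KN(SiMe3)2, 18-crown-6, THF, −78 °C) with 2-oxoethyl acetate should then give the Z enoate 20.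

Further compounds
F1 | step 10 | tert-butyl (6S,7S,8S)-8-[(2,2,6,6-tetramethylpiperidin-1-yl)oxy]germacra-1(10),4,11(13)-trien-15,6-olid-12-oate (C1=C10 E) | C/C1=C\CCC2=C[C@H](OC2=O)[C@H](C(=C)C(=O)OC(C)(C)C)[C@@H](ON3C(C)(C)CCCC3(C)C)C1
F2 | step 8 | tert-butyl (2E,4S,6E)-8-acetoxy-6-methyl-2-[(4,4,5,5-tetramethyl-1,3,2-dioxaborolan-2-yl)methyl]-4-[(2,2,6,6-tetramethylpiperidin-1-yl)oxy]octa-2,6-dienoate | CC(=O)OC/C=C(\C)C[C@H](ON1C(C)(C)CCCC1(C)C)/C=C(\CB2OC(C)(C)C(C)(C)O2)C(=O)OC(C)(C)C
F3 | step 14 | tert-butyl (5R,6S,7R,8R,10S)-8-({2-[bis(2,2,2-trifluoroethoxy)phosphoryl]propanoyl}oxy)-15-methoxy-6,15-epoxyelema-1,3,11(13)-trien-12-oate | C=C[C@]1(C)C[C@@H](OC(=O)C(C)P(=O)(OCC(F)(F)F)OCC(F)(F)F)[C@@H](C(=C)C(=O)OC(C)(C)C)[C@H]2OC(OC)C(=C)[C@@H]12
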